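The vessel was closed and stirred, so the E charged stayed in it in some form, and I kept a budget of it.

common to all: J 27 mM

| run | E | remark | time |
|---|---|---|---|
| west | 43 mM | run made earlier |  |
| south-east | 42 mM | run made earlier |  |
| north | 62 mM | run made earlier |  |
| autumn | 53.0 mM |  | 25 h |
| summer | 40.0 mM |  | 25 h |

- west (time / h: J / %, G / %): 1.00: 52, 43; 3.00: 32, 50; 6.00: 27, 51; 8.00: 27, 47; 12.0: 24, 50
- south-east (time / h: J / %, G / %): 1.00: 52, 41; 3.00: 34, 50; 6.00: 30, 48; 8.00: 26, 49; 12.0: 25, 47
- north (time / h: J / %, G / %): 2.50: 20, 57; 5.00: 11, 52; 8.00: 6, 49; 10.0: 4, 48; 12.0: 6, 45

(readings scatter by 1.5 percentage points)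

- for G the X are counted in
- as a solid, counted per litre of solution: X
- what may be going on: G <-> L; E + G -> Q; J + E -> D + G; E + D <-> Z; X <-> G

1. part of the J that has reacted at the end, autumn
2. part of the J that has reacted at the end, summer
3. what raising the concentration of E from its lowest to its highest value here does to the part of the J that has reacted (changes below 5 percentage points count as none) (no change / it rises / it falls)

J stalled near 24% in the west flask but fell to 6% in the north flask with more E, so I took E as the limiting reagent in the west and south-east flasks. My first way was a ledger: E charged over J reacted at the last reading gave 2.10 in the west flask and 2.07 in the south-east flask. I called their mean, 2.08, the E toll, the E spent per J reacted.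

My second way was a count. A J takes one E, its D can take a second into Z, and each Q takes another, so with every D bound and no Q the toll would be 2, and any D left free would bring it lower. If the 26 percentage points missing from J and G in the west flask were Q, with every D bound it would reach 2.34, but L may hold part of them. The ledger fell between those two counts.

The ledger would cheat if E were still unspent at the last reading. However, west J moved from 27% to 24% after 6.00 h, close to the scatter of 1.5 points. In the north flask, the toll allowed 29.7 mM of J, more than the 27 mM charged, and J nearly ran out there, as the ledger required.

So I joined the two ends: E over the toll below the crossing, the J charge above it. The crossing stood at 56.3 mM, and autumn lay below it. My reckoning gave 71.1% for summer and 94.2% for autumn.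

The forecast said 74% (68% to 81%) for summer and 92% (85% to 98%) for autumn, and for the part reacted on going from the lowest E to the highest it said: it rises. It was higher than mine in summer and lower in autumn, and it allowed that “Slow late drift, perhaps E released from Z, could add a few percent”.

    G ⇌ L (K = 0.300, k = 2.14 × 10⁻⁵ s⁻¹)
    E + G → Q (k = 0.00161 L mol⁻¹ s⁻¹)
    J + E → D + G (k = 0.00681 L mol⁻¹ s⁻¹)
    E + D ⇌ Z, settled at all times (K = 17800 L mol⁻¹)
    X ⇌ G, rate k5*(cs5 - [G]) while solid is left; crystals form when [G] > cs5 (solubility = 22.0 mM, k = 0.00103 s⁻¹)

The flask gave 74.6% in summer and 90.0% in autumn, and for the part reacted on going from the lowest E to the highest it gave: it rises, by 15 points. In summer E was first to run out, with 0.62% of its charge free at 25.0 h. The toll, taken on the E no longer free, came to 1.97 in summer and 2.16 in autumn, where 0.89% of the E charge stood free at 25.0 h. A neighbour of summer held 16 mM of J, less than the 19.2 mM its E could pay for at the read toll; there J ran out first, with 1.82% left.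

(The earlier runs and the new flask were generated by integration for an exercise; noise was put on by code.)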